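## Retrosynthetic overview

1. Target 30 ⇐ aldehyde 26 (Z-enyne by Peterson olefination at C4) ⇐ 22 (C13–Br by invertive bromination; C10 acetate already in place) ⇐ oxocane alcohol 21.
2. Key disconnection (new): oxocane 21 ⇐ tetrahydrofuran 18 by a chloronium-triggered ring expansion that makes C6–O, C7–Cl and C9–Cl in one step.
3. 18 ⇐ trans-epoxy alcohol 17 (5-endo opening) ⇐ anti-chlorohydrin / 1,3-syn diol 16.
4. 16 ⇐ aldol of α-chloroaldehyde 8 (C4–C10) with methyl ketone 12 (C11–C15), then 1,3-syn reduction; 8 ⇐ but-3-yn-1-ol, 12 ⇐ methyl (S)-2-hydroxybutanoate.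
5. Ring order: the tetrahydrofuran (ring A: O, C9–C12) is made first (step 12) and is then enlarged to the eight-membered oxocane (step 13), the only ring of the target.

Conventions: atom labels C1–C15 are the chain labels of the C15 skeleton (C1 = alkyne CH, C6 and C12 = the two ring C–O carbons, C15 = ethyl CH3). The target is (6S,7S,9S,10S,12R,13R), with C6 and C12 side chains trans across the ring oxygen. TBS = tert-butyldimethylsilyl, TBDPS = tert-butyldiphenylsilyl, TIPS = triisopropylsilyl.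

Assumption: in step 5 the (2S,5S) enantiomer of 2,5-diphenylpyrrolidine is taken as the one that gives the (R)-chloride; if the sense is the reverse, the (2R,5R) amine is used.

## Route

Step 1
Reactants: 1 but-3-yn-1-ol
Product: 2 tert-butyl(but-3-yn-1-yloxy)diphenylsilane
Conditions: TBDPSCl, imidazole, CH2Cl2, 0 °C → rt
Reagents that add atoms: tert-butyl(chloro)diphenylsilane CC(C)(C)[Si](Cl)(c1ccccc1)c1ccccc1
Why: Standard silyl ether formation on a primary alcohol; the robust TBDPS group masks C4–OH until step 17.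

Step 2
Reactants: 2 tert-butyl(but-3-yn-1-yloxy)diphenylsilane; 3 2-(2-bromoethyl)-1,3-dioxolane
Product: 5 tert-butyl{[6-(1,3-dioxolan-2-yl)hex-3-yn-1-yl]oxy}diphenylsilane, via lithium acetylide 4 (not isolated)
Conditions: n-BuLi, THF, −78 °C; then 3, DMPU, −78 °C → rt
Reagents that add atoms: none
Why: SN2 alkylation of the lithium acetylide with the primary bromide brings in C8–C10, with C10 masked as the acetal.

Step 3
Reactants: 5 tert-butyl{[6-(1,3-dioxolan-2-yl)hex-3-yn-1-yl]oxy}diphenylsilane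
Product: 6 tert-butyl{[(3Z)-6-(1,3-dioxolan-2-yl)hex-3-en-1-yl]oxy}diphenylsilane
Conditions: H2 (1 atm), Pd/CaCO3 poisoned with Pb(OAc)2, quinoline, EtOAc, rt
Reagents that add atoms: none
Why: Lindlar semi-hydrogenation adds H2 syn to the alkyne and gives the (Z)-C6=C7 alkene that the ring expansion needs.

Step 4
Reactants: 6 tert-butyl{[(3Z)-6-(1,3-dioxolan-2-yl)hex-3-en-1-yl]oxy}diphenylsilane
Product: 7 (4Z)-7-(TBDPSO)hept-4-enal
Conditions: AcOH/THF/H2O (3:1:1), 45 °C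
Reagents that add atoms: water O
Why: Acid-catalysed acetal hydrolysis frees the C10 aldehyde while the TBDPS ether and the Z-alkene are untouched.

Step 5
Reactants: 7 (4Z)-7-(TBDPSO)hept-4-enal
Product: 8 (2R,4Z)-7-(TBDPSO)-2-chlorohept-4-enal
Conditions: NCS, (2S,5S)-2,5-diphenylpyrrolidine (10 mol%), CH2Cl2, 0 °C → rt; used crude at once
Reagents that add atoms: N-chlorosuccinimide O=C1CCC(=O)N1Cl
Why: Enamine-catalysed asymmetric α-chlorination of an aldehyde: the C2-symmetric amine blocks one enamine face so that NCS sets C9 as R.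

Step 6
Reactants: 9 methyl (2S)-2-hydroxybutanoate
Product: 10 methyl (2S)-2-(TBSO)butanoate
Conditions: TBSCl, imidazole, DMF, rt
Reagents that add atoms: tert-butyl(chloro)dimethylsilane CC(C)(C)[Si](C)(C)Cl
Why: Standard silyl ether formation; the chiral-pool stereocentre becomes C13 (S) and a bulky silyl ether cannot act as a neighbouring group later.

Step 7
Reactants: 10 methyl (2S)-2-(TBSO)butanoate
Product: 11 (2S)-2-(TBSO)-N-methoxy-N-methylbutanamide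
Conditions: MeNH(OMe)·HCl, i-PrMgCl, THF, −20 → 0 °C
Reagents that add atoms: N,O-dimethylhydroxylamine hydrochloride CNOC.Cl
Why: Weinreb amide formation by aminolysis of the ester with the magnesium amide; the α-stereocentre is not deprotonated under these conditions.

Step 8
Reactants: 11 (2S)-2-(TBSO)-N-methoxy-N-methylbutanamide
Product: 12 (3S)-3-(TBSO)pentan-2-one
Conditions: MeMgBr, THF, 0 °C
Reagents that add atoms: methylmagnesium bromide C[Mg]Br
Why: Weinreb ketone synthesis: the chelated tetrahedral adduct stops the reaction at mono-addition and gives the methyl ketone (C11 = CH3, C12 = C=O).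

Step 9
Reactants: 12 (3S)-3-(TBSO)pentan-2-one; 8 (2R,4Z)-7-(TBDPSO)-2-chlorohept-4-enal
Product: 14 (3S,6S,7R,9Z)-3-(TBSO)-12-(TBDPSO)-7-chloro-6-hydroxydodec-9-en-4-one, via lithium enolate 13 (not isolated)
Conditions: LiN(i-Pr)2, THF, −78 °C; then 8, −78 °C; AcOH quench
Reagents that add atoms: none
Why: Aldol addition of the kinetic methyl-ketone lithium enolate to the α-chloroaldehyde; Cornforth/polar Felkin–Anh control gives the 1,2-anti chlorohydrin and so sets C10 as S.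

Step 10
Reactants: 14 (3S,6S,7R,9Z)-3-(TBSO)-12-(TBDPSO)-7-chloro-6-hydroxydodec-9-en-4-one
Product: 16 (3S,4R,6S,7R,9Z)-3-(TBSO)-12-(TBDPSO)-7-chlorododec-9-ene-4,6-diol, via diethylboron chelate 15 (not isolated)
Conditions: Et2BOMe, THF/MeOH (4:1), −78 °C; NaBH4; then MeOH co-evaporation
Reagents that add atoms: none
Why: Narasaka–Prasad reduction: hydride adds axially to the six-membered boron chelate and gives the 1,3-syn diol, which sets C12 as R.

Step 11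
Reactants: 16 (3S,4R,6S,7R,9Z)-3-(TBSO)-12-(TBDPSO)-7-chlorododec-9-ene-4,6-diol
Product: 17 (2R,3S)-3-(TBSO)-1-{(2S,3S)-3-[(2Z)-5-(TBDPSO)pent-2-en-1-yl]oxiran-2-yl}pentan-2-ol
Conditions: KOH, EtOH, 0 °C (short reaction time)
Reagents that add atoms: none
Why: Intramolecular Williamson reaction of the anti-chlorohydrin: the C10 alkoxide displaces the C9 chloride with inversion and gives the trans C9–C10 epoxide.

Step 12
Reactants: 17 (2R,3S)-3-(TBSO)-1-{(2S,3S)-3-[(2Z)-5-(TBDPSO)pent-2-en-1-yl]oxiran-2-yl}pentan-2-ol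
Product: 18 (2R,3S,5R)-2-[(2Z)-5-(TBDPSO)pent-2-en-1-yl]-5-[(1S)-1-(TBSO)propyl]oxolan-3-ol
Conditions: BF3·OEt2 (0.2 equiv), CH2Cl2, −40 → 0 °C
Reagents that add atoms: none
Why: Lewis-acid-catalysed 5-endo epoxide opening by the C12 hydroxyl at C9 with inversion gives the 2,5-cis-2,3-trans tetrahydrofuran (C9 R) and returns the free C10 hydroxyl.

Step 13
Reactants: 18 (2R,3S,5R)-2-[(2Z)-5-(TBDPSO)pent-2-en-1-yl]-5-[(1S)-1-(TBSO)propyl]oxolan-3-ol
Product: 21 (2R,4S,5S,7S,8S)-8-[2-(TBDPSO)ethyl]-5,7-dichloro-2-[(1S)-1-(TBSO)propyl]oxocan-4-ol, via titanium alkoxide 19 (not isolated), via bicyclic oxonium ion 20 (not isolated)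
Conditions: ClTi(Oi-Pr)3 (1.1 equiv), CH2Cl2, 0 °C; then t-BuOCl (1.1 equiv), −40 → −20 °C; aq. NaHCO3
Reagents that add atoms: tert-butyl hypochlorite CC(C)(C)OCl; chlorotitanium triisopropoxide CC(C)O[Ti](Cl)(OC(C)C)OC(C)C
Why: Proposed new method: the C10 hydroxyl is first bound to tetravalent titanium as alkoxide 19, then t-BuOCl transfers Cl+ to the Z-alkene while the tetrahydrofuran oxygen attacks C6 anti (5-endo, nucleophile-assisted), giving the cis-fused bicyclic oxonium ion 20 with the C5 chain and C7–Cl on the convex face (sets C6 S and C7 S, threo from the Z-alkene); the chlorotitanate that is held on the C10 oxygen then passes its chloride to the neighbouring bridgehead C9 from the back of the C9–O+ bond through a five-membered transition state, which cuts C9–O with inversion (C9 S, trans to C10–O), leaves C6–O–C12 as the eight-membered ring and steers the chloride away from the two other oxonium carbons C6 and C12; the closest known reaction types are the bromonium-induced ring expansion of tetrahydrofurans through bicyclic oxonium ions and the titanium-alkoxide-directed chloride delivery in the dichlorination of allylic alcohols.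

Step 14
Reactants: 21 (2R,4S,5S,7S,8S)-8-[2-(TBDPSO)ethyl]-5,7-dichloro-2-[(1S)-1-(TBSO)propyl]oxocan-4-ol
Product: 22 (2R,4S,5S,7S,8S)-8-[2-(TBDPSO)ethyl]-5,7-dichloro-2-[(1S)-1-(TBSO)propyl]oxocan-4-yl acetate
Conditions: Ac2O, pyridine, DMAP (cat.), CH2Cl2, 0 °C → rt
Reagents that add atoms: acetic anhydride CC(=O)OC(C)=O
Why: DMAP-catalysed acylation of the secondary C10 alcohol; the base is too weak to close the trans chlorohydrin to an epoxide.

Step 15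
Reactants: 22 (2R,4S,5S,7S,8S)-8-[2-(TBDPSO)ethyl]-5,7-dichloro-2-[(1S)-1-(TBSO)propyl]oxocan-4-yl acetate
Product: 23 (2R,4S,5S,7S,8S)-8-[2-(TBDPSO)ethyl]-5,7-dichloro-2-[(1S)-1-hydroxypropyl]oxocan-4-yl acetate
Conditions: camphorsulfonic acid (0.3 equiv), MeOH/CH2Cl2 (1:1), 0 °C → rt
Reagents that add atoms: none
Why: Selective acid-catalysed methanolysis of a silyl ether: the secondary TBS ether is cleaved far faster than the primary TBDPS ether, and the acetate survives.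

Step 16
Reactants: 23 (2R,4S,5S,7S,8S)-8-[2-(TBDPSO)ethyl]-5,7-dichloro-2-[(1S)-1-hydroxypropyl]oxocan-4-yl acetate
Product: 24 (2R,4S,5S,7S,8S)-2-[(1R)-1-bromopropyl]-8-[2-(TBDPSO)ethyl]-5,7-dichlorooxocan-4-yl acetate
Conditions: CBr4, P(n-Oct)3, toluene, 70 °C
Reagents that add atoms: carbon tetrabromide BrC(Br)(Br)Br
Why: Appel-type bromination: SN2 displacement by bromide with inversion turns C13 (S)–OH into C13 (R)–Br.

Step 17
Reactants: 24 (2R,4S,5S,7S,8S)-2-[(1R)-1-bromopropyl]-8-[2-(TBDPSO)ethyl]-5,7-dichlorooxocan-4-yl acetate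
Product: 25 (2R,4S,5S,7S,8S)-2-[(1R)-1-bromopropyl]-5,7-dichloro-8-(2-hydroxyethyl)oxocan-4-yl acetate
Conditions: HF·pyridine, pyridine, THF, 0 °C → rt
Reagents that add atoms: none
Why: Fluoride-mediated silyl ether cleavage under mildly acidic conditions removes the TBDPS group without touching the acetate or the secondary halides.

Step 18
Reactants: 25 (2R,4S,5S,7S,8S)-2-[(1R)-1-bromopropyl]-5,7-dichloro-8-(2-hydroxyethyl)oxocan-4-yl acetate
Product: 26 (2R,4S,5S,7S,8S)-2-[(1R)-1-bromopropyl]-5,7-dichloro-8-(2-oxoethyl)oxocan-4-yl acetate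
Conditions: Dess–Martin periodinane, CH2Cl2, 0 °C → rt
Reagents that add atoms: none
Why: Dess–Martin oxidation gives the C4 aldehyde under neutral conditions, which avoids β-elimination of the ring oxygen.

Step 19
Reactants: 26 (2R,4S,5S,7S,8S)-2-[(1R)-1-bromopropyl]-5,7-dichloro-8-(2-oxoethyl)oxocan-4-yl acetate; 27 1,3-bis(triisopropylsilyl)prop-1-yne
Product: 29 (2R,4S,5S,7S,8S)-2-[(1R)-1-bromopropyl]-5,7-dichloro-8-[(2Z)-5-(triisopropylsilyl)pent-2-en-4-yn-1-yl]oxocan-4-yl acetate, via lithiated propyne 28 (not isolated)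
Conditions: 27, n-BuLi, THF, −78 °C; then 26, −78 °C → rt; H2O
Reagents that add atoms: none
Why: Peterson olefination with the lithiated bis(silyl)propyne: syn-elimination of silanolate from the kinetically favoured adduct gives the (Z)-C3=C4 enyne.

Step 20
Reactants: 29 (2R,4S,5S,7S,8S)-2-[(1R)-1-bromopropyl]-5,7-dichloro-8-[(2Z)-5-(triisopropylsilyl)pent-2-en-4-yn-1-yl]oxocan-4-yl acetate
Product: 30 (2R,4S,5S,7S,8S)-2-[(1R)-1-bromopropyl]-5,7-dichloro-8-[(2Z)-pent-2-en-4-yn-1-yl]oxocan-4-yl acetate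
Conditions: Bu4NF, THF, −20 → 0 °C (short reaction time)
Reagents that add atoms: none
Why: Fluoride-induced protodesilylation of the alkynylsilane frees the terminal alkyne; low temperature and short time spare the acetate and the halides.

## Compound list

1 | but-3-yn-1-ol | C#CCCO | starting material
2 | tert-butyl(but-3-yn-1-yloxy)diphenylsilane | C#CCCO[Si](c1ccccc1)(c1ccccc1)C(C)(C)C | intermediate
3 | 2-(2-bromoethyl)-1,3-dioxolane | BrCCC1OCCO1 | starting material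
4 | [4-(TBDPSO)but-1-yn-1-yl]lithium (lithium acetylide of 2) | [Li]C#CCCO[Si](c1ccccc1)(c1ccccc1)C(C)(C)C | intermediate
5 | tert-butyl{[6-(1,3-dioxolan-2-yl)hex-3-yn-1-yl]oxy}diphenylsilane | O1CCOC1CCC#CCCO[Si](c1ccccc1)(c1ccccc1)C(C)(C)C | intermediate
6 | tert-butyl{[(3Z)-6-(1,3-dioxolan-2-yl)hex-3-en-1-yl]oxy}diphenylsilane | O1CCOC1CC/C=C\CCO[Si](c1ccccc1)(c1ccccc1)C(C)(C)C | intermediate
7 | (4Z)-7-(TBDPSO)hept-4-enal | O=CCC/C=C\CCO[Si](c1ccccc1)(c1ccccc1)C(C)(C)C | intermediate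
8 | (2R,4Z)-7-(TBDPSO)-2-chlorohept-4-enal | O=C[C@H](Cl)C/C=C\CCO[Si](c1ccccc1)(c1ccccc1)C(C)(C)C | intermediate
9 | methyl (2S)-2-hydroxybutanoate | CC[C@H](O)C(=O)OC | starting material
10 | methyl (2S)-2-(TBSO)butanoate | CC[C@H](O[Si](C)(C)C(C)(C)C)C(=O)OC | intermediate
11 | (2S)-2-(TBSO)-N-methoxy-N-methylbutanamide | CC[C@H](O[Si](C)(C)C(C)(C)C)C(=O)N(C)OC | intermediate
12 | (3S)-3-(TBSO)pentan-2-one | CC[C@H](O[Si](C)(C)C(C)(C)C)C(C)=O | intermediate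
13 | lithium (3S)-3-(TBSO)pent-1-en-2-olate (kinetic enolate of 12) | CC[C@H](O[Si](C)(C)C(C)(C)C)C(=C)O[Li] | intermediate
14 | (3S,6S,7R,9Z)-3-(TBSO)-12-(TBDPSO)-7-chloro-6-hydroxydodec-9-en-4-one | CC[C@H](O[Si](C)(C)C(C)(C)C)C(=O)C[C@H](O)[C@H](Cl)C/C=C\CCO[Si](c1ccccc1)(c1ccccc1)C(C)(C)C | intermediate
15 | (3S,6S,7R,9Z)-3-(TBSO)-12-(TBDPSO)-7-chloro-6-[(diethylboranyl)oxy]dodec-9-en-4-one (boron chelate of 14) | CC[C@H](O[Si](C)(C)C(C)(C)C)C(=O)C[C@H](OB(CC)CC)[C@H](Cl)C/C=C\CCO[Si](c1ccccc1)(c1ccccc1)C(C)(C)C | intermediate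
16 | (3S,4R,6S,7R,9Z)-3-(TBSO)-12-(TBDPSO)-7-chlorododec-9-ene-4,6-diol | CC[C@H](O[Si](C)(C)C(C)(C)C)[C@H](O)C[C@H](O)[C@H](Cl)C/C=C\CCO[Si](c1ccccc1)(c1ccccc1)C(C)(C)C | intermediate
17 | (2R,3S)-3-(TBSO)-1-{(2S,3S)-3-[(2Z)-5-(TBDPSO)pent-2-en-1-yl]oxiran-2-yl}pentan-2-ol | CC[C@H](O[Si](C)(C)C(C)(C)C)[C@H](O)C[C@@H]1O[C@H]1C/C=C\CCO[Si](c1ccccc1)(c1ccccc1)C(C)(C)C | intermediate
18 | (2R,3S,5R)-2-[(2Z)-5-(TBDPSO)pent-2-en-1-yl]-5-[(1S)-1-(TBSO)propyl]oxolan-3-ol | CC[C@H](O[Si](C)(C)C(C)(C)C)[C@H]1C[C@H](O)[C@@H](C/C=C\CCO[Si](c2ccccc2)(c2ccccc2)C(C)(C)C)O1 | intermediate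
19 | chlorobis(propan-2-olato)titanium alkoxide of 18 (Ti on the C10 oxygen) | CC[C@H](O[Si](C)(C)C(C)(C)C)[C@H]1C[C@H](O[Ti](Cl)(OC(C)C)OC(C)C)[C@@H](C/C=C\CCO[Si](c2ccccc2)(c2ccccc2)C(C)(C)C)O1 | intermediate
20 | cis-fused 1-oxoniabicyclo[3.3.0]octane zwitterion (6S,7S,9R,10S,12R): O+ bonded to C6, C9 and C12; C6 carries 2-(TBDPSO)ethyl, C7 Cl, C10 the chlorotitanate O–Ti(Cl)(Oi-Pr)2(Ot-Bu), C12 (1S)-1-(TBSO)propyl | CC[C@H](O[Si](C)(C)C(C)(C)C)[C@H]1C[C@H](O[Ti-](Cl)(OC(C)C)(OC(C)C)OC(C)(C)C)[C@H]2C[C@H](Cl)[C@H](CCO[Si](c3ccccc3)(c3ccccc3)C(C)(C)C)[O+]12 | intermediate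
21 | (2R,4S,5S,7S,8S)-8-[2-(TBDPSO)ethyl]-5,7-dichloro-2-[(1S)-1-(TBSO)propyl]oxocan-4-ol | CC(C)(C)[Si](c1ccccc1)(c1ccccc1)OCC[C@@H]1O[C@@H]([C@@H](O[Si](C)(C)C(C)(C)C)CC)C[C@H](O)[C@@H](Cl)C[C@@H]1Cl | intermediate
22 | (2R,4S,5S,7S,8S)-8-[2-(TBDPSO)ethyl]-5,7-dichloro-2-[(1S)-1-(TBSO)propyl]oxocan-4-yl acetate | CC(C)(C)[Si](c1ccccc1)(c1ccccc1)OCC[C@@H]1O[C@@H]([C@@H](O[Si](C)(C)C(C)(C)C)CC)C[C@H](OC(C)=O)[C@@H](Cl)C[C@@H]1Cl | intermediate
23 | (2R,4S,5S,7S,8S)-8-[2-(TBDPSO)ethyl]-5,7-dichloro-2-[(1S)-1-hydroxypropyl]oxocan-4-yl acetate | CC(C)(C)[Si](c1ccccc1)(c1ccccc1)OCC[C@@H]1O[C@@H]([C@@H](O)CC)C[C@H](OC(C)=O)[C@@H](Cl)C[C@@H]1Cl | intermediate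
24 | (2R,4S,5S,7S,8S)-2-[(1R)-1-bromopropyl]-8-[2-(TBDPSO)ethyl]-5,7-dichlorooxocan-4-yl acetate | CC(C)(C)[Si](c1ccccc1)(c1ccccc1)OCC[C@@H]1O[C@@H]([C@H](Br)CC)C[C@H](OC(C)=O)[C@@H](Cl)C[C@@H]1Cl | intermediate
25 | (2R,4S,5S,7S,8S)-2-[(1R)-1-bromopropyl]-5,7-dichloro-8-(2-hydroxyethyl)oxocan-4-yl acetate | OCC[C@@H]1O[C@@H]([C@H](Br)CC)C[C@H](OC(C)=O)[C@@H](Cl)C[C@@H]1Cl | intermediate
26 | (2R,4S,5S,7S,8S)-2-[(1R)-1-bromopropyl]-5,7-dichloro-8-(2-oxoethyl)oxocan-4-yl acetate | O=CC[C@@H]1O[C@@H]([C@H](Br)CC)C[C@H](OC(C)=O)[C@@H](Cl)C[C@@H]1Cl | intermediate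
27 | 1,3-bis(triisopropylsilyl)prop-1-yne | CC(C)[Si](C(C)C)(C(C)C)CC#C[Si](C(C)C)(C(C)C)C(C)C | starting material
28 | [1,3-bis(triisopropylsilyl)prop-2-yn-1-yl]lithium | CC(C)[Si](C(C)C)(C(C)C)C([Li])C#C[Si](C(C)C)(C(C)C)C(C)C | intermediate
29 | (2R,4S,5S,7S,8S)-2-[(1R)-1-bromopropyl]-5,7-dichloro-8-[(2Z)-5-(triisopropylsilyl)pent-2-en-4-yn-1-yl]oxocan-4-yl acetate | CC(C)[Si](C(C)C)(C(C)C)C#C/C=C\C[C@@H]1O[C@@H]([C@H](Br)CC)C[C@H](OC(C)=O)[C@@H](Cl)C[C@@H]1Cl | intermediate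
30 | (2R,4S,5S,7S,8S)-2-[(1R)-1-bromopropyl]-5,7-dichloro-8-[(2Z)-pent-2-en-4-yn-1-yl]oxocan-4-yl acetate (CNP0251465.2) | C#C/C=C\C[C@@H]1O[C@@H]([C@H](Br)CC)C[C@H](OC(C)=O)[C@@H](Cl)C[C@@H]1Cl | target

## Step count and risks

Total step count: 20. Longest linear sequence: 17 steps (steps 1–5 and 9–20, from but-3-yn-1-ol); the ketone branch (steps 6–8) has 3 steps.

Steps most likely to fail:

Step 13 (proposed new method). Three things can go wrong. The chloride may add directly to the chloronium ion (vicinal dichloride). The titanium-bound C10 oxygen may attack C6 in a 6-endo mode. The oxonium ion 20, strained by the endo C13 side chain, may be opened at C6 or C12 and not at C9.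
Fallback (known chemistry: the ring is closed by olefin metathesis, and chlorine and acetate are added to the ring alkene afterwards). It sets out from 10 and comes back at 22. i-Bu2AlH (CH2Cl2, −78 °C) reduces 10 to (2S)-2-(TBSO)butanal F1, and reagent-controlled allylboration with Ipc2B(allyl) (the enantiomer matched with Felkin control) gives (4R,5S)-5-(TBSO)hept-1-en-4-ol F2. Commercial (3R)-3-hydroxyoxolan-2-one is turned with Tf2O and 2,6-lutidine into (3R)-2-oxooxolan-3-yl trifluoromethanesulfonate F3. The sodium alkoxide of F2 (NaH, THF, 0 °C) displaces the triflate with inversion and gives the ether lactone (3S)-3-{[(4R,5S)-5-(TBSO)hept-1-en-4-yl]oxy}oxolan-2-one F4, which already holds the C6–O–C12 ether. i-Bu2AlH gives the lactol (3S)-3-{[(4R,5S)-5-(TBSO)hept-1-en-4-yl]oxy}oxolan-2-ol F5. A second reagent-controlled allylboration (Ipc2B(allyl), enantiomer chosen for the 7R alcohol) gives (3S,4R)-3-{[(4R,5S)-5-(TBSO)hept-1-en-4-yl]oxy}hept-6-ene-1,4-diol F6. TBDPSCl and imidazole silylate the primary hydroxyl to give (3S,4R)-1-(TBDPSO)-3-{[(4R,5S)-5-(TBSO)hept-1-en-4-yl]oxy}hept-6-en-4-ol F7. Ring-closing metathesis with RuCl2(=CHPh)(PCy3)(H2IMes) (second-generation Grubbs catalyst, CH2Cl2, 40 °C) gives the oxocene (2S,3R,5Z,8R)-2-[2-(TBDPSO)ethyl]-8-[(1S)-1-(TBSO)propyl]-3,4,7,8-tetrahydro-2H-oxocin-3-ol F8. CCl4 and P(n-Oct)3 (toluene, 80 °C) replace the C7 hydroxyl by chloride with inversion to give (2S,3S,5Z,8R)-3-chloro-2-[2-(TBDPSO)ethyl]-8-[(1S)-1-(TBSO)propyl]-3,4,7,8-tetrahydro-2H-oxocine F9. t-BuOCl in AcOH then adds Cl and OAc anti across C9=C10, and 22 is separated from its regio- and face isomers by chromatography. This last step has no regio- or facial control, which is why it is only the fallback.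

Step 16 (bromination at C13). The carbinol is hindered and sits next to the ring C–O carbon, so elimination or participation of the ring oxygen (retention, ring contraction) can compete with clean inversion.
Fallback (two-stage sulfonate displacement instead of phosphonium activation). It sets out from 23 and comes back at 24. ClCH2SO2Cl and 2,6-lutidine (CH2Cl2, 0 °C) convert 23 into the chloromethanesulfonate (2R,4S,5S,7S,8S)-8-[2-(TBDPSO)ethyl]-5,7-dichloro-2-{(1S)-1-[(chloromethanesulfonyl)oxy]propyl}oxocan-4-yl acetate F10, and LiBr in THF/DMPU displaces it by SN2 with inversion to give 24.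

Step 19 (Z-enyne by Peterson olefination). The organolithium reagent meets an acetate, three secondary halides and a β-alkoxy aldehyde that can eliminate, and the Z/E ratio depends on the aldehyde.
Fallback (vinyl iodide and cross-coupling instead of a lithium reagent). It sets out from 26 and comes back at 29. Stork–Zhao olefination of 26 with the ylide from (iodomethyl)triphenylphosphonium iodide and NaN(SiMe3)2 (THF/DMPU, −78 °C) gives the vinyl iodide (2R,4S,5S,7S,8S)-2-[(1R)-1-bromopropyl]-5,7-dichloro-8-[(2Z)-3-iodoprop-2-en-1-yl]oxocan-4-yl acetate F11, and Sonogashira coupling with (triisopropylsilyl)acetylene (Pd(PPh3)4, CuI, Et2NH, rt) gives 29.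

Further compounds

F1 | step 13 | (2S)-2-(TBSO)butanal | CC[C@H](O[Si](C)(C)C(C)(C)C)C=O
F2 | step 13 | (4R,5S)-5-(TBSO)hept-1-en-4-ol | CC[C@H](O[Si](C)(C)C(C)(C)C)[C@H](O)CC=C
F3 | step 13 | (3R)-2-oxooxolan-3-yl trifluoromethanesulfonate | O=C1OCC[C@H]1OS(=O)(=O)C(F)(F)F
F4 | step 13 | (3S)-3-{[(4R,5S)-5-(TBSO)hept-1-en-4-yl]oxy}oxolan-2-one | O=C1OCC[C@@H]1O[C@H](CC=C)[C@H](CC)O[Si](C)(C)C(C)(C)C
F5 | step 13 | (3S)-3-{[(4R,5S)-5-(TBSO)hept-1-en-4-yl]oxy}oxolan-2-ol | OC1OCC[C@@H]1O[C@H](CC=C)[C@H](CC)O[Si](C)(C)C(C)(C)C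
F6 | step 13 | (3S,4R)-3-{[(4R,5S)-5-(TBSO)hept-1-en-4-yl]oxy}hept-6-ene-1,4-diol | OCC[C@H](O[C@H](CC=C)[C@H](CC)O[Si](C)(C)C(C)(C)C)[C@H](O)CC=C
F7 | step 13 | (3S,4R)-1-(TBDPSO)-3-{[(4R,5S)-5-(TBSO)hept-1-en-4-yl]oxy}hept-6-en-4-ol | CC(C)(C)[Si](c1ccccc1)(c1ccccc1)OCC[C@H](O[C@H](CC=C)[C@H](CC)O[Si](C)(C)C(C)(C)C)[C@H](O)CC=C
F8 | step 13 | (2S,3R,5Z,8R)-2-[2-(TBDPSO)ethyl]-8-[(1S)-1-(TBSO)propyl]-3,4,7,8-tetrahydro-2H-oxocin-3-ol | CC(C)(C)[Si](c1ccccc1)(c1ccccc1)OCC[C@@H]1O[C@@H]([C@@H](O[Si](C)(C)C(C)(C)C)CC)C/C=C\C[C@H]1O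
F9 | step 13 | (2S,3S,5Z,8R)-3-chloro-2-[2-(TBDPSO)ethyl]-8-[(1S)-1-(TBSO)propyl]-3,4,7,8-tetrahydro-2H-oxocine | CC(C)(C)[Si](c1ccccc1)(c1ccccc1)OCC[C@@H]1O[C@@H]([C@@H](O[Si](C)(C)C(C)(C)C)CC)C/C=C\C[C@@H]1Cl
F10 | step 16 | (2R,4S,5S,7S,8S)-8-[2-(TBDPSO)ethyl]-5,7-dichloro-2-{(1S)-1-[(chloromethanesulfonyl)oxy]propyl}oxocan-4-yl acetate | CC(C)(C)[Si](c1ccccc1)(c1ccccc1)OCC[C@@H]1O[C@@H]([C@@H](OS(=O)(=O)CCl)CC)C[C@H](OC(C)=O)[C@@H](Cl)C[C@@H]1Cl
F11 | step 19 | (2R,4S,5S,7S,8S)-2-[(1R)-1-bromopropyl]-5,7-dichloro-8-[(2Z)-3-iodoprop-2-en-1-yl]oxocan-4-yl acetate | I/C=C\C[C@@H]1O[C@@H]([C@H](Br)CC)C[C@H](OC(C)=O)[C@@H](Cl)C[C@@H]1Cl
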